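**Retrosynthetic overview**
1. Target 24 ⇒ 5,8-dimethoxy chalcone 22 (oxidative demethylation to the quinone, then reduction) ⇒ chromene-6-carbonitrile 17 (MeMgBr, then Claisen–Schmidt).
2. 17 ⇒ ring-closing metathesis across C3=C4 of aryl ether 16. The benzene ring is bought; the pyran is the only ring made and closes in step 8.
3. Side-chain carbinol ⇒ Schenck ene reaction on the prenyl terminus. O1–C8a ⇒ SNAr of (S)-linalool, the bought source of the only stereocentre, on aryl fluoride 11.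
4. C4–C4a ⇒ aromatic Claisen [3,3] rearrangement of allyl ether 7, then allyl→propenyl shift; arene from 3-fluoro-4-methoxyphenol.

Assumption: (S)-(+)-linalool (coriandrol) is bought in high enantiomeric purity; the ee of the target equals that of this lot. The route has not been run; conditions are proposed from standard practice.

**Step 1**
Reactants: 1 3-fluoro-4-methoxyphenol
Product: 3 4-fluoro-2-hydroxy-5-methoxybenzaldehyde, via magnesium-bound 4-fluoro-2-(hydroxymethyl)-5-methoxyphenol 2 (not isolated)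
Conditions: MgCl2, Et3N, (CH2O)n, MeCN, reflux; then aq. HCl
Reagents that add atoms: paraformaldehyde (formaldehyde, C=O)
Why: Magnesium-phenoxide-directed ortho-formylation (Casiraghi–Skattebøl) attacks only ortho to OH, at the less hindered site para to F, and a second formaldehyde oxidises the benzylic alkoxide by hydride transfer.

**Step 2**
Reactants: 3 4-fluoro-2-hydroxy-5-methoxybenzaldehyde
Product: 5 4-fluoro-2-hydroxy-5-methoxybenzonitrile, via (E)-4-fluoro-2-hydroxy-5-methoxybenzaldehyde oxime 4 (not isolated)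
Conditions: NH2OH·HCl, HCO2Na, HCO2H, 100 °C
Reagents that add atoms: hydroxylamine hydrochloride (Cl.NO)
Why: Oxime formation and formic-acid-mediated dehydration give the nitrile, a non-enolisable para-activator for the later SNAr and a latent acyl group.

**Step 3**
Reactants: 5 4-fluoro-2-hydroxy-5-methoxybenzonitrile, 6 allyl bromide
Product: 7 4-fluoro-5-methoxy-2-(prop-2-en-1-yloxy)benzonitrile
Conditions: K2CO3, DMF, 50 °C
Reagents that add atoms: none
Why: Williamson O-allylation of an acidic cyanophenol is fast and clean.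

**Step 4**
Reactants: 7 4-fluoro-5-methoxy-2-(prop-2-en-1-yloxy)benzonitrile
Product: 10 4-fluoro-2-hydroxy-5-methoxy-3-[(1E)-prop-1-en-1-yl]benzonitrile, via racemic 4-fluoro-3-methoxy-6-oxo-5-(prop-2-en-1-yl)cyclohexa-1,3-diene-1-carbonitrile 8 (not isolated), via 4-fluoro-2-hydroxy-5-methoxy-3-(prop-2-en-1-yl)benzonitrile 9 (not isolated)
Conditions: 1,2-dichlorobenzene, 185 °C; then PdCl2(MeCN)2 (5 mol %), 80 °C, same pot
Reagents that add atoms: none
Why: The aromatic Claisen [3,3]-sigmatropic rearrangement forges the future C4–C4a bond at the only free ortho position, the dienone rearomatises, and Pd(II) shifts the allyl double bond into conjugation (E favoured; any Z isomer converges in step 8).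

**Step 5**
Reactants: 10 4-fluoro-2-hydroxy-5-methoxy-3-[(1E)-prop-1-en-1-yl]benzonitrile
Product: 11 4-fluoro-2,5-dimethoxy-3-[(1E)-prop-1-en-1-yl]benzonitrile
Conditions: MeI, K2CO3, DMF, rt
Reagents that add atoms: methyl iodide (CI)
Why: O-Methylation removes the acidic phenol, which would otherwise shut down the SNAr, and sets up the para-dimethoxy pair cleaved in step 11.

**Step 6**
Reactants: 11 4-fluoro-2,5-dimethoxy-3-[(1E)-prop-1-en-1-yl]benzonitrile, 12 (S)-(+)-linalool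
Product: 14 4-{[(3S)-3,7-dimethylocta-1,6-dien-3-yl]oxy}-2,5-dimethoxy-3-[(1E)-prop-1-en-1-yl]benzonitrile, via potassium (3S)-3,7-dimethylocta-1,6-dien-3-olate 13 (not isolated)
Conditions: KHMDS, THF, 0 °C; then 11, DMF, 18-crown-6 (cat.), rt → 45 °C
Reagents that add atoms: none
Why: SNAr of the tertiary potassium alkoxide on the para-cyano aryl fluoride forms only the aryl–O bond, so the carbinol C–O bond is never broken and the (S) centre of linalool becomes C2 unchanged; both ortho positions are blocked, so the ether cannot undergo a productive Claisen shift.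

**Step 7**
Reactants: 14 4-{[(3S)-3,7-dimethylocta-1,6-dien-3-yl]oxy}-2,5-dimethoxy-3-[(1E)-prop-1-en-1-yl]benzonitrile
Product: 16 4-{[(3S,5E)-7-hydroxy-3,7-dimethylocta-1,5-dien-3-yl]oxy}-2,5-dimethoxy-3-[(1E)-prop-1-en-1-yl]benzonitrile, via 4-{[(3S,5E)-7-hydroperoxy-3,7-dimethylocta-1,5-dien-3-yl]oxy}-2,5-dimethoxy-3-[(1E)-prop-1-en-1-yl]benzonitrile 15 (not isolated)
Conditions: O2, TPP (cat.), CH2Cl2, white LED, 0 °C; then PPh3, rt
Reagents that add atoms: oxygen (O=O)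
Why: The Schenck ene reaction of singlet oxygen picks the trisubstituted olefin and gives the E tertiary allylic hydroperoxide, which PPh3 reduces; the secondary regioisomer (roughly 1:1) is removed by chromatography and the stereocentre is untouched.

**Step 8**
Reactants: 16 4-{[(3S,5E)-7-hydroxy-3,7-dimethylocta-1,5-dien-3-yl]oxy}-2,5-dimethoxy-3-[(1E)-prop-1-en-1-yl]benzonitrile
Product: 17 (2S)-2-[(2E)-4-hydroxy-4-methylpent-2-en-1-yl]-5,8-dimethoxy-2-methyl-2H-chromene-6-carbonitrile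
Conditions: Grubbs II (5 mol %), CH2Cl2, 40 °C, dark
Reagents that add atoms: none
Why: Ring-closing metathesis joins the aryl propenyl and the vinyl on the quaternary carbon into the six-membered 2H-chromene with loss of propene; no bond at C2 is touched, and the alternative with the side-chain olefin would be a seven-membered ring.

**Step 9**
Reactants: 17 (2S)-2-[(2E)-4-hydroxy-4-methylpent-2-en-1-yl]-5,8-dimethoxy-2-methyl-2H-chromene-6-carbonitrile
Product: 19 1-{(2S)-2-[(2E)-4-hydroxy-4-methylpent-2-en-1-yl]-5,8-dimethoxy-2-methyl-2H-chromen-6-yl}ethan-1-one, via N-magnesiated 1-{(2S)-2-[(2E)-4-hydroxy-4-methylpent-2-en-1-yl]-5,8-dimethoxy-2-methyl-2H-chromen-6-yl}ethan-1-imine 18 (not isolated)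
Conditions: MeMgBr (4 equiv), CuBr·SMe2 (5 mol %), THF, 0 → 60 °C; then sat. aq. NH4Cl, rt
Reagents that add atoms: methylmagnesium bromide (C[Mg]Br), water (O)
Why: Grignard addition to the nitrile stops at the metallo-imine, which hydrolyses at pH 5 to the methyl ketone without exposing the tertiary allylic alcohol to strong acid.

**Step 10**
Reactants: 19 1-{(2S)-2-[(2E)-4-hydroxy-4-methylpent-2-en-1-yl]-5,8-dimethoxy-2-methyl-2H-chromen-6-yl}ethan-1-one, 20 benzaldehyde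
Product: 22 (2E)-1-{(2S)-2-[(2E)-4-hydroxy-4-methylpent-2-en-1-yl]-5,8-dimethoxy-2-methyl-2H-chromen-6-yl}-3-phenylprop-2-en-1-one, via 3-hydroxy-1-{(2S)-2-[(2E)-4-hydroxy-4-methylpent-2-en-1-yl]-5,8-dimethoxy-2-methyl-2H-chromen-6-yl}-3-phenylpropan-1-one (both carbinol epimers) 21 (not isolated)
Conditions: KOH, EtOH, rt
Reagents that add atoms: none
Why: Claisen–Schmidt aldol condensation with a non-enolisable aldehyde gives the E-chalcone by E1cB dehydration.

**Step 11**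
Reactants: 22 (2E)-1-{(2S)-2-[(2E)-4-hydroxy-4-methylpent-2-en-1-yl]-5,8-dimethoxy-2-methyl-2H-chromen-6-yl}-3-phenylprop-2-en-1-one
Product: 24 (2E)-1-{(2S)-5,8-dihydroxy-2-[(2E)-4-hydroxy-4-methylpent-2-en-1-yl]-2-methyl-2H-chromen-6-yl}-3-phenylprop-2-en-1-one, via (2S)-2-[(2E)-4-hydroxy-4-methylpent-2-en-1-yl]-2-methyl-6-[(2E)-3-phenylprop-2-enoyl]-2H-chromene-5,8-dione 23 (not isolated)
Conditions: CAN (2.5 equiv), MeCN/H2O, 0 °C, 10 min; then aq. Na2S2O4, rt
Reagents that add atoms: water (O)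
Why: Cerium(IV) oxidative demethylation turns the para-dimethoxy pair into the p-quinone (water attacks the ipso carbons, methanol leaves) and dithionite reduces it at once to the hydroquinone, removing both methyl groups without Lewis acid.

**Compound list**
1 | 3-fluoro-4-methoxyphenol | COc1ccc(O)cc1F | starting material
2 | 4-fluoro-2-(hydroxymethyl)-5-methoxyphenol (magnesium-bound) | COc1cc(CO)c(O)cc1F | intermediate
3 | 4-fluoro-2-hydroxy-5-methoxybenzaldehyde | COc1cc(C=O)c(O)cc1F | intermediate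
4 | (E)-4-fluoro-2-hydroxy-5-methoxybenzaldehyde oxime | COc1cc(/C=N/O)c(O)cc1F | intermediate
5 | 4-fluoro-2-hydroxy-5-methoxybenzonitrile | COc1cc(C#N)c(O)cc1F | intermediate
6 | allyl bromide | C=CCBr | starting material
7 | 4-fluoro-5-methoxy-2-(prop-2-en-1-yloxy)benzonitrile | COc1cc(C#N)c(OCC=C)cc1F | intermediate
8 | 4-fluoro-3-methoxy-6-oxo-5-(prop-2-en-1-yl)cyclohexa-1,3-diene-1-carbonitrile (racemic) | N#CC1=CC(OC)=C(F)C(CC=C)C1=O | intermediate
9 | 4-fluoro-2-hydroxy-5-methoxy-3-(prop-2-en-1-yl)benzonitrile | COc1cc(C#N)c(O)c(CC=C)c1F | intermediate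
10 | 4-fluoro-2-hydroxy-5-methoxy-3-[(1E)-prop-1-en-1-yl]benzonitrile | COc1cc(C#N)c(O)c(/C=C/C)c1F | intermediate
11 | 4-fluoro-2,5-dimethoxy-3-[(1E)-prop-1-en-1-yl]benzonitrile | COc1cc(C#N)c(OC)c(/C=C/C)c1F | intermediate
12 | (S)-(+)-linalool, (3S)-3,7-dimethylocta-1,6-dien-3-ol | C=C[C@@](C)(O)CCC=C(C)C | starting material
13 | potassium (3S)-3,7-dimethylocta-1,6-dien-3-olate | C=C[C@@](C)([O-])CCC=C(C)C.[K+] | intermediate
14 | 4-{[(3S)-3,7-dimethylocta-1,6-dien-3-yl]oxy}-2,5-dimethoxy-3-[(1E)-prop-1-en-1-yl]benzonitrile | COc1cc(C#N)c(OC)c(/C=C/C)c1O[C@](C)(C=C)CCC=C(C)C | intermediate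
15 | 4-{[(3S,5E)-7-hydroperoxy-3,7-dimethylocta-1,5-dien-3-yl]oxy}-2,5-dimethoxy-3-[(1E)-prop-1-en-1-yl]benzonitrile | COc1cc(C#N)c(OC)c(/C=C/C)c1O[C@](C)(C=C)C/C=C/C(C)(C)OO | intermediate
16 | 4-{[(3S,5E)-7-hydroxy-3,7-dimethylocta-1,5-dien-3-yl]oxy}-2,5-dimethoxy-3-[(1E)-prop-1-en-1-yl]benzonitrile | COc1cc(C#N)c(OC)c(/C=C/C)c1O[C@](C)(C=C)C/C=C/C(C)(C)O | intermediate
17 | (2S)-2-[(2E)-4-hydroxy-4-methylpent-2-en-1-yl]-5,8-dimethoxy-2-methyl-2H-chromene-6-carbonitrile | CC(C)(O)/C=C/C[C@@]1(C)C=Cc2c(OC)c(C#N)cc(OC)c2O1 | intermediate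
18 | 1-{(2S)-2-[(2E)-4-hydroxy-4-methylpent-2-en-1-yl]-5,8-dimethoxy-2-methyl-2H-chromen-6-yl}ethan-1-imine (formed as its N–MgBr salt) | CC(C)(O)/C=C/C[C@@]1(C)C=Cc2c(OC)c(C(C)=N)cc(OC)c2O1 | intermediate
19 | 1-{(2S)-2-[(2E)-4-hydroxy-4-methylpent-2-en-1-yl]-5,8-dimethoxy-2-methyl-2H-chromen-6-yl}ethan-1-one | CC(C)(O)/C=C/C[C@@]1(C)C=Cc2c(OC)c(C(C)=O)cc(OC)c2O1 | intermediate
20 | benzaldehyde | O=Cc1ccccc1 | starting material
21 | 3-hydroxy-1-{(2S)-2-[(2E)-4-hydroxy-4-methylpent-2-en-1-yl]-5,8-dimethoxy-2-methyl-2H-chromen-6-yl}-3-phenylpropan-1-one (both carbinol epimers) | CC(C)(O)/C=C/C[C@@]1(C)C=Cc2c(OC)c(C(=O)CC(O)c3ccccc3)cc(OC)c2O1 | intermediate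
22 | (2E)-1-{(2S)-2-[(2E)-4-hydroxy-4-methylpent-2-en-1-yl]-5,8-dimethoxy-2-methyl-2H-chromen-6-yl}-3-phenylprop-2-en-1-one | CC(C)(O)/C=C/C[C@@]1(C)C=Cc2c(OC)c(C(=O)/C=C/c3ccccc3)cc(OC)c2O1 | intermediate
23 | (2S)-2-[(2E)-4-hydroxy-4-methylpent-2-en-1-yl]-2-methyl-6-[(2E)-3-phenylprop-2-enoyl]-2H-chromene-5,8-dione | CC(C)(O)/C=C/C[C@@]1(C)C=CC2=C(O1)C(=O)C=C(C(=O)/C=C/c3ccccc3)C2=O | intermediate
24 | (2E)-1-{(2S)-5,8-dihydroxy-2-[(2E)-4-hydroxy-4-methylpent-2-en-1-yl]-2-methyl-2H-chromen-6-yl}-3-phenylprop-2-en-1-one (CNP0327890.1) | CC(C)(O)/C=C/C[C@@]1(C)C=Cc2c(O)c(C(=O)/C=C/c3ccccc3)cc(O)c2O1 | target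

**Totals**
Total steps: 11. Longest linear sequence: 11 (1 → 24); 6, 12 and 20 each enter in a single step.

**Steps most likely to fail**

Step 6 (SNAr). A tertiary alkoxide must attack a fluoride flanked by OMe and propenyl and activated only by the para nitrile. The fallback sets out from 11 and comes back at 17. Ozonolysis of 11 (O3, CH2Cl2/MeOH, −78 °C; Me2S) cuts the propenyl group to 4-fluoro-3-formyl-2,5-dimethoxybenzonitrile F1, whose fluoride now has an ortho-formyl as well as a para-cyano activator. Alkoxide 13 displaces it at −20 °C to give 4-{[(3S)-3,7-dimethylocta-1,6-dien-3-yl]oxy}-3-formyl-2,5-dimethoxybenzonitrile F2. Wittig methylenation (Ph3P=CH2, THF, 0 °C) gives 4-{[(3S)-3,7-dimethylocta-1,6-dien-3-yl]oxy}-3-ethenyl-2,5-dimethoxybenzonitrile F3. Photooxygenation and PPh3 as in step 7 give, through 3-ethenyl-4-{[(3S,5E)-7-hydroperoxy-3,7-dimethylocta-1,5-dien-3-yl]oxy}-2,5-dimethoxybenzonitrile F4, the alcohol 3-ethenyl-4-{[(3S,5E)-7-hydroxy-3,7-dimethylocta-1,5-dien-3-yl]oxy}-2,5-dimethoxybenzonitrile F5. Grubbs II then closes F5 to 17 with loss of ethene. The aryl carbon that becomes C4 is still the one installed by the Claisen step.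

Step 7 (Schenck ene). About half the material goes to the secondary hydroperoxide, and the aryl propenyl group is a slower competing site. The fallback sets out from 14 and comes back at 16. mCPBA (NaHCO3, CH2Cl2, 0 °C) epoxidises only the trisubstituted olefin to 4-{[(3S)-5-(3,3-dimethyloxiran-2-yl)-3-methylpent-1-en-3-yl]oxy}-2,5-dimethoxy-3-[(1E)-prop-1-en-1-yl]benzonitrile F6 (both epoxide epimers). PhSeNa (PhSeSePh, NaBH4, EtOH) opens it at the secondary carbon to 4-{[(3S)-7-hydroxy-3,7-dimethyl-6-(phenylselanyl)oct-1-en-3-yl]oxy}-2,5-dimethoxy-3-[(1E)-prop-1-en-1-yl]benzonitrile F7. H2O2 (THF, 0 °C → rt) gives the selenoxide 4-{[(3S)-7-hydroxy-3,7-dimethyl-6-(phenylseleninyl)oct-1-en-3-yl]oxy}-2,5-dimethoxy-3-[(1E)-prop-1-en-1-yl]benzonitrile F8. Its syn-elimination can only run away from the quaternary carbinol and gives 16 as a single regioisomer.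

Step 11 (CAN). The medium is acidic and oxidising, while the tertiary allylic alcohol, the electron-rich chromene and the acylquinone are all sensitive. The fallback sets out from 19 and comes back at 24. Both methyl ethers are cleaved under basic SN2 conditions before the enone exists (NaSEt, DMF, 110 °C, dark), giving 1-{(2S)-5,8-dihydroxy-2-[(2E)-4-hydroxy-4-methylpent-2-en-1-yl]-2-methyl-2H-chromen-6-yl}ethan-1-one F9. Claisen–Schmidt condensation with 20 (KOH, EtOH, argon) then passes through the aldol 1-{(2S)-5,8-dihydroxy-2-[(2E)-4-hydroxy-4-methylpent-2-en-1-yl]-2-methyl-2H-chromen-6-yl}-3-hydroxy-3-phenylpropan-1-one F10 to 24.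

**Further compounds**
F1 | step 6 | 4-fluoro-3-formyl-2,5-dimethoxybenzonitrile | COc1cc(C#N)c(OC)c(C=O)c1F
F2 | step 6 | 4-{[(3S)-3,7-dimethylocta-1,6-dien-3-yl]oxy}-3-formyl-2,5-dimethoxybenzonitrile | COc1cc(C#N)c(OC)c(C=O)c1O[C@](C)(C=C)CCC=C(C)C
F3 | step 6 | 4-{[(3S)-3,7-dimethylocta-1,6-dien-3-yl]oxy}-3-ethenyl-2,5-dimethoxybenzonitrile | COc1cc(C#N)c(OC)c(C=C)c1O[C@](C)(C=C)CCC=C(C)C
F4 | step 6 | 3-ethenyl-4-{[(3S,5E)-7-hydroperoxy-3,7-dimethylocta-1,5-dien-3-yl]oxy}-2,5-dimethoxybenzonitrile | COc1cc(C#N)c(OC)c(C=C)c1O[C@](C)(C=C)C/C=C/C(C)(C)OO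
F5 | step 6 | 3-ethenyl-4-{[(3S,5E)-7-hydroxy-3,7-dimethylocta-1,5-dien-3-yl]oxy}-2,5-dimethoxybenzonitrile | COc1cc(C#N)c(OC)c(C=C)c1O[C@](C)(C=C)C/C=C/C(C)(C)O
F6 | step 7 | 4-{[(3S)-5-(3,3-dimethyloxiran-2-yl)-3-methylpent-1-en-3-yl]oxy}-2,5-dimethoxy-3-[(1E)-prop-1-en-1-yl]benzonitrile (both epoxide epimers) | COc1cc(C#N)c(OC)c(/C=C/C)c1O[C@](C)(C=C)CCC2OC2(C)C
F7 | step 7 | 4-{[(3S)-7-hydroxy-3,7-dimethyl-6-(phenylselanyl)oct-1-en-3-yl]oxy}-2,5-dimethoxy-3-[(1E)-prop-1-en-1-yl]benzonitrile (both C6 epimers) | COc1cc(C#N)c(OC)c(/C=C/C)c1O[C@](C)(C=C)CCC([Se]c2ccccc2)C(C)(C)O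
F8 | step 7 | 4-{[(3S)-7-hydroxy-3,7-dimethyl-6-(phenylseleninyl)oct-1-en-3-yl]oxy}-2,5-dimethoxy-3-[(1E)-prop-1-en-1-yl]benzonitrile | COc1cc(C#N)c(OC)c(/C=C/C)c1O[C@](C)(C=C)CCC([Se](=O)c2ccccc2)C(C)(C)O
F9 | step 11 | 1-{(2S)-5,8-dihydroxy-2-[(2E)-4-hydroxy-4-methylpent-2-en-1-yl]-2-methyl-2H-chromen-6-yl}ethan-1-one | CC(C)(O)/C=C/C[C@@]1(C)C=Cc2c(O)c(C(C)=O)cc(O)c2O1
F10 | step 11 | 1-{(2S)-5,8-dihydroxy-2-[(2E)-4-hydroxy-4-methylpent-2-en-1-yl]-2-methyl-2H-chromen-6-yl}-3-hydroxy-3-phenylpropan-1-one (both carbinol epimers) | CC(C)(O)/C=C/C[C@@]1(C)C=Cc2c(O)c(C(=O)CC(O)c3ccccc3)cc(O)c2O1
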